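**Strategy.** The route rests on a [3+3] disconnection of the cyclohexanone ring of the aryl-bearing tetralone (unit A) into the arene fragment C4–C4a–C8a and the acyl fragment C1–C2–C3 that carries the second tetralone (unit B). In one operation a 2-lithioaryl(silyl)methoxide acylates an E-acrylate ester (C8a–C1), the new ortho ketone triggers a Brook shift, and the resulting siloxybenzyl anion closes onto the alkene terminus (C4–C3). The step exploits the ortho placement, on the benzene ring of unit A, of the aryl ketone C1 and the benzylic carbinol C4. Its precursors are a bromoaryl(silyl)methanol from 4-methylsalicylaldehyde and the acrylate of an (R)-hydroxytetralone made from benzoquinone.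

Key step: step 12

Remark: C1–C8a number unit A as a 3,4-dihydronaphthalen-1(2H)-one and primed locants number unit B the same way; ArB denotes the protected unit B aryl group of 11 and 12, (6R)-2,2-di-tert-butyl-6-[(tert-butyldimethylsilyl)oxy]-8-methyl-5,6-dihydronaphtho[1,8-de][1,3,2]dioxasilin-9-yl.

Step 1
Reactants: 1 3-methylbut-2-enal
Product: 2 (E)-trimethyl[(3-methylbuta-1,3-dien-1-yl)oxy]silane
Conditions: TMSCl, Et3N, ZnCl2 (cat.), toluene, 70 °C
Reagents that add atoms: chlorotrimethylsilane, C[Si](C)(C)Cl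
Why: Silyl dienol ether formation, in which amine-mediated γ-deprotonation and O-silylation of the enal should give the conjugated E-1-siloxydiene.

Step 2
Reactants: 2 (E)-trimethyl[(3-methylbuta-1,3-dien-1-yl)oxy]silane; 3 1,4-benzoquinone
Product: 5 5-hydroxy-7-methylnaphthalene-1,4-dione (7-methyljuglone), via Diels–Alder adduct 4 (not isolated)
Conditions: toluene, 25 °C; then CrO3, H2SO4, H2O, acetone, 0 °C
Reagents that add atoms: none
Why: Diels–Alder reaction of the electron-rich siloxydiene with the symmetric quinone (siloxy carbon becomes C5, methyl carbon C7) followed by Jones oxidation, which cleaves the silyl ether, oxidises the allylic alcohol and, after enolisation, the naphthalenetriol to the quinone, so that the stereocentres of 4 are lost on aromatisation.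

Step 3
Reactants: 5 5-hydroxy-7-methylnaphthalene-1,4-dione
Product: 7 5-hydroxy-7-methyl-2,3-dihydronaphthalene-1,4-dione, via naphthalenetriol 6 (not isolated)
Conditions: SnCl2·2H2O, aq. HCl, THF, 60 °C, argon
Reagents that add atoms: none
Why: Two-electron quinone reduction by SnCl2 followed by acid-catalysed ketonisation of the hydroquinone ring, a tautomer that the peri O–H···O=C hydrogen bond should stabilise as in β-hydrojuglone.

Step 4
Reactants: 7 5-hydroxy-7-methyl-2,3-dihydronaphthalene-1,4-dione
Product: 8 (4R)-4,8-dihydroxy-6-methyl-3,4-dihydronaphthalen-1(2H)-one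
Conditions: RuCl(p-cymene)[(R,R)-TsDPEN] (cat.), HCO2H–Et3N azeotrope, CH2Cl2, 25 °C, argon
Reagents that add atoms: none
Why: Noyori–Ikariya asymmetric transfer hydrogenation, in which hydride should go to the non-chelated, more electrophilic ketone (the other is deactivated as a hydrogen-bonded vinylogous acid) and the (R,R)-ligand should set C4′ as R through the aryl-directed transition state that gives (R)-1-tetralol from 1-tetralone.

Step 5
Reactants: 8 (4R)-4,8-dihydroxy-6-methyl-3,4-dihydronaphthalen-1(2H)-one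
Product: 9 (4R)-4-[(tert-butyldimethylsilyl)oxy]-8-hydroxy-6-methyl-3,4-dihydronaphthalen-1(2H)-one
Conditions: TBSCl, imidazole, DMF, 0 °C; K2CO3, MeOH work-up
Reagents that add atoms: tert-butyl(chloro)dimethylsilane, CC(C)(C)[Si](C)(C)Cl
Why: Silyl ether formation at the secondary benzylic alcohol, the phenol being tied up in a hydrogen bond to the peri ketone and any aryl silyl ether being cleaved again by the mild basic work-up.

Step 6
Reactants: 9 (4R)-4-[(tert-butyldimethylsilyl)oxy]-8-hydroxy-6-methyl-3,4-dihydronaphthalen-1(2H)-one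
Product: 10 (5R)-5-[(tert-butyldimethylsilyl)oxy]-1-hydroxy-3-methyl-8-oxo-5,6,7,8-tetrahydronaphthalene-2-carbaldehyde
Conditions: MgCl2, Et3N, (CH2O)n, THF, reflux
Reagents that add atoms: paraformaldehyde (as formaldehyde), C=O
Why: Magnesium-mediated ortho-formylation (Casnati–Skattebøl type), in which the magnesium phenoxide delivers formaldehyde to the only free ortho position and a second formaldehyde oxidises the resulting benzylic alkoxide to the aldehyde.

Step 7
Reactants: 10 (5R)-5-[(tert-butyldimethylsilyl)oxy]-1-hydroxy-3-methyl-8-oxo-5,6,7,8-tetrahydronaphthalene-2-carbaldehyde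
Product: 11 (6R)-2,2-di-tert-butyl-6-[(tert-butyldimethylsilyl)oxy]-8-methyl-5,6-dihydronaphtho[1,8-de][1,3,2]dioxasiline-9-carbaldehyde (phenol oxygen and ketone enol oxygen of 10 bridged by Si(t-Bu)2)
Conditions: t-Bu2Si(OTf)2, Et3N, CH2Cl2, 0 → 25 °C
Reagents that add atoms: di-tert-butylsilyl bis(trifluoromethanesulfonate), CC(C)(C)[Si](OS(=O)(=O)C(F)(F)F)(OS(=O)(=O)C(F)(F)F)C(C)(C)C
Why: O-silylation of the phenol by the silyl bis-triflate followed by intramolecular silyl enol ether formation at the peri ketone should close a six-membered dioxasiline that masks phenol and ketone together against organolithium reagents.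

Step 8
Reactants: 11 (6R)-2,2-di-tert-butyl-6-[(tert-butyldimethylsilyl)oxy]-8-methyl-5,6-dihydronaphtho[1,8-de][1,3,2]dioxasiline-9-carbaldehyde
Product: 12 ethyl (2E)-3-ArB-prop-2-enoate
Conditions: (EtO)2P(O)CH2CO2Et, NaH, THF, 0 → 25 °C
Reagents that add atoms: triethyl phosphonoacetate, CCOC(=O)CP(=O)(OCC)OCC
Why: Horner–Wadsworth–Emmons olefination with a stabilised phosphonate anion should give the E-acrylate.

Step 9
Reactants: 13 2-hydroxy-4-methylbenzaldehyde
Product: 14 4-methyl-2-[(triisopropylsilyl)oxy]benzaldehyde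
Conditions: TIPSCl, imidazole, DMF, 25 °C
Reagents that add atoms: chlorotriisopropylsilane, CC(C)[Si](Cl)(C(C)C)C(C)C
Why: Silyl ether formation at the phenol, the bulky and non-coordinating TIPS group being chosen so that it does not direct the lithiation of the next step.

Step 10
Reactants: 14 4-methyl-2-[(triisopropylsilyl)oxy]benzaldehyde
Product: 16 2-bromo-4-methyl-6-[(triisopropylsilyl)oxy]benzaldehyde, via lithiated amino alkoxide 15 (not isolated)
Conditions: LiN(Me)CH2CH2NMe2, THF, −20 °C; n-BuLi, −20 °C; BrCl2CCCl2Br, −78 °C; aq. NH4Cl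
Reagents that add atoms: 1,2-dibromo-1,1,2,2-tetrachloroethane, ClC(Cl)(Br)C(Cl)(Cl)Br
Why: Directed ortho-metalation through an in situ α-amino alkoxide, in which the lithium amide adds to the aldehyde, its diamine arm directs n-BuLi to the only free ortho position, and electrophilic bromination followed by hydrolysis returns the aldehyde.

Step 11
Reactants: 16 2-bromo-4-methyl-6-[(triisopropylsilyl)oxy]benzaldehyde
Product: 17 rac-{2-bromo-4-methyl-6-[(triisopropylsilyl)oxy]phenyl}[dimethyl(phenyl)silyl]methanol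
Conditions: PhMe2SiLi, THF, −78 °C; aq. NH4Cl at −78 °C
Reagents that add atoms: dimethyl(phenyl)silyllithium, [Li][Si](C)(C)c1ccccc1
Why: 1,2-Addition of a silyllithium to the aldehyde with a cold quench so that the α-silyl alkoxide does not undergo Brook rearrangement; the carbinol centre forms racemic, which is immaterial because it becomes planar in step 12.

Step 12
Reactants: 17 rac-{2-bromo-4-methyl-6-[(triisopropylsilyl)oxy]phenyl}[dimethyl(phenyl)silyl]methanol; 12 ethyl (2E)-3-ArB-prop-2-enoate
Product: 21 (3R,4S)-3-ArB-4-{[dimethyl(phenyl)silyl]oxy}-7-methyl-5-[(triisopropylsilyl)oxy]-3,4-dihydronaphthalen-1(2H)-one, via dilithio species 18 (not isolated), via keto alkoxide 19 (not isolated), via siloxybenzyllithium 20 (not isolated)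
Conditions: t-BuLi (3 equiv), sparteine (enantiomer as required for 21), Et2O, −78 °C; 12 in toluene, −78 → 0 °C; aq. NH4Cl
Reagents that add atoms: none
Why: Proposed new method: t-BuLi deprotonates the carbinol and exchanges bromine for lithium to give 18, whose aryllithium adds to the ester carbonyl of 12 and expels ethoxide (bond C1–C8a, ketone 19); the new ortho acyl group makes a benzylic carbanion accessible, so the α-silyl alkoxide undergoes a [1,2]-Brook shift to the siloxybenzyllithium 20 (an o-quinodimethane enolate), which closes onto the alkene terminus (bond C3–C4) and leaves the tetralone enolate that is protonated on work-up. The closest known reaction types are the Parham-type acylation of aryllithiums made by halogen–lithium exchange, Brook-rearrangement anion relay, and the ring closure of hydroxy-o-quinodimethanes onto a conjugated alkene known from photoenol chemistry; their merger into one [3+3] annulation has no direct precedent. The only ring closed is the cyclohexanone of unit A, by thermal disrotatory 6π closure of the triene C4=C4a–C8a=C1–C2=C3 (formally a 6-endo-trig conjugate addition), driven by rearomatisation of the benzene ring. C3 and C4 are created together: the E alkene holds unit B outward and the siloxy group at C4 should also sit outward because the inward position collides with the C1 substituents, so disrotation places them cis, the same arrangement that a product-like transition state with a pseudo-axial C4–O bond (no peri clash with the C5 silyl ether) prefers. The remote C4′ centre cannot bias the helical sense of closure, so the absolute configuration (3R,4S) has to come from the lithium-bound sparteine, by analogy with diamine-controlled rearrangements and cyclisations of α-oxybenzyllithiums, and the diamine enantiomer that gives this configuration is to be found by trial. The step needs 1,2- instead of 1,4-addition to the acrylate and no second addition to ketone 19, which the di-ortho-substituted aryl group at C3 and the immediate conversion of 19 into enolate 20 should secure, while the bulky TIPS group should suppress oxygen-to-carbon silyl migration to the benzylic anion.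

Step 13
Reactants: 21 (3R,4S)-3-ArB-4-{[dimethyl(phenyl)silyl]oxy}-7-methyl-5-[(triisopropylsilyl)oxy]-3,4-dihydronaphthalen-1(2H)-one
Product: 22 (3R,4S)-3-[(5R)-1,5-dihydroxy-3-methyl-8-oxo-5,6,7,8-tetrahydronaphthalen-2-yl]-4,5-dihydroxy-7-methyl-3,4-dihydronaphthalen-1(2H)-one
Conditions: HF·pyridine, pyridine, THF, 0 → 25 °C
Reagents that add atoms: none
Why: Global fluoride-mediated desilylation, in which cleavage of the silylene sets free the phenol and the enol that tautomerises to the C1′ ketone, under buffered conditions that should not ionise the two benzylic alcohols.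

**Compound list**

1 | 3-methylbut-2-enal | CC(C)=CC=O | starting material
2 | (E)-trimethyl[(3-methylbuta-1,3-dien-1-yl)oxy]silane | C=C(C)/C=C/O[Si](C)(C)C | intermediate
3 | 1,4-benzoquinone | O=C1C=CC(=O)C=C1 | starting material
4 | rac-7-methyl-5-[(trimethylsilyl)oxy]-4a,5,8,8a-tetrahydronaphthalene-1,4-dione (cis-fused endo adduct, racemic, configuration not encoded) | O=C1C=CC(=O)C2C1CC(C)=CC2O[Si](C)(C)C | intermediate
5 | 5-hydroxy-7-methylnaphthalene-1,4-dione (7-methyljuglone) | Cc1cc(O)c2c(c1)C(=O)C=CC2=O | intermediate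
6 | 7-methylnaphthalene-1,4,5-triol | Cc1cc(O)c2c(O)ccc(O)c2c1 | intermediate
7 | 5-hydroxy-7-methyl-2,3-dihydronaphthalene-1,4-dione | Cc1cc(O)c2c(c1)C(=O)CCC2=O | intermediate
8 | (4R)-4,8-dihydroxy-6-methyl-3,4-dihydronaphthalen-1(2H)-one | O=C1CC[C@@H](O)c2cc(C)cc(O)c21 | intermediate
9 | (4R)-4-[(tert-butyldimethylsilyl)oxy]-8-hydroxy-6-methyl-3,4-dihydronaphthalen-1(2H)-one | O=C1CC[C@@H](O[Si](C)(C)C(C)(C)C)c2cc(C)cc(O)c21 | intermediate
10 | (5R)-5-[(tert-butyldimethylsilyl)oxy]-1-hydroxy-3-methyl-8-oxo-5,6,7,8-tetrahydronaphthalene-2-carbaldehyde | O=Cc1c(C)cc2c(c1O)C(=O)CC[C@H]2O[Si](C)(C)C(C)(C)C | intermediate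
11 | (6R)-2,2-di-tert-butyl-6-[(tert-butyldimethylsilyl)oxy]-8-methyl-5,6-dihydronaphtho[1,8-de][1,3,2]dioxasiline-9-carbaldehyde | O=Cc1c(C)cc2c3c1O[Si](C(C)(C)C)(C(C)(C)C)OC3=CC[C@H]2O[Si](C)(C)C(C)(C)C | intermediate
12 | ethyl (2E)-3-ArB-prop-2-enoate | CCOC(=O)/C=C/c1c(C)cc2c3c1O[Si](C(C)(C)C)(C(C)(C)C)OC3=CC[C@H]2O[Si](C)(C)C(C)(C)C | intermediate
13 | 2-hydroxy-4-methylbenzaldehyde | Cc1ccc(C=O)c(O)c1 | starting material
14 | 4-methyl-2-[(triisopropylsilyl)oxy]benzaldehyde | Cc1ccc(C=O)c(O[Si](C(C)C)(C(C)C)C(C)C)c1 | intermediate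
15 | lithium {[2-(dimethylamino)ethyl](methyl)amino}{2-lithio-4-methyl-6-[(triisopropylsilyl)oxy]phenyl}methanolate | [Li]c1cc(C)cc(O[Si](C(C)C)(C(C)C)C(C)C)c1C(O[Li])N(C)CCN(C)C | intermediate
16 | 2-bromo-4-methyl-6-[(triisopropylsilyl)oxy]benzaldehyde | Cc1cc(Br)c(C=O)c(O[Si](C(C)C)(C(C)C)C(C)C)c1 | intermediate
17 | rac-{2-bromo-4-methyl-6-[(triisopropylsilyl)oxy]phenyl}[dimethyl(phenyl)silyl]methanol | Cc1cc(Br)c(C(O)[Si](C)(C)c2ccccc2)c(O[Si](C(C)C)(C(C)C)C(C)C)c1 | intermediate
18 | lithium [dimethyl(phenyl)silyl]{2-lithio-4-methyl-6-[(triisopropylsilyl)oxy]phenyl}methanolate | [Li]c1cc(C)cc(O[Si](C(C)C)(C(C)C)C(C)C)c1C(O[Li])[Si](C)(C)c1ccccc1 | intermediate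
19 | lithium [dimethyl(phenyl)silyl]{2-[(2E)-3-ArB-prop-2-enoyl]-4-methyl-6-[(triisopropylsilyl)oxy]phenyl}methanolate | Cc1cc(O[Si](C(C)C)(C(C)C)C(C)C)c(C(O[Li])[Si](C)(C)c2ccccc2)c(c1)C(=O)/C=C/c1c(C)cc2c3c1O[Si](C(C)(C)C)(C(C)(C)C)OC3=CC[C@H]2O[Si](C)(C)C(C)(C)C | intermediate
20 | α-{[dimethyl(phenyl)silyl]oxy}benzyllithium of the 2-[(2E)-3-ArB-prop-2-enoyl] arene (o-quinodimethane enolate, drawn as the C-lithio form) | Cc1cc(O[Si](C(C)C)(C(C)C)C(C)C)c(C([Li])O[Si](C)(C)c2ccccc2)c(c1)C(=O)/C=C/c1c(C)cc2c3c1O[Si](C(C)(C)C)(C(C)(C)C)OC3=CC[C@H]2O[Si](C)(C)C(C)(C)C | intermediate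
21 | (3R,4S)-3-ArB-4-{[dimethyl(phenyl)silyl]oxy}-7-methyl-5-[(triisopropylsilyl)oxy]-3,4-dihydronaphthalen-1(2H)-one | Cc1cc(O[Si](C(C)C)(C(C)C)C(C)C)c2c(c1)C(=O)C[C@H](c1c(C)cc3c4c1O[Si](C(C)(C)C)(C(C)(C)C)OC4=CC[C@H]3O[Si](C)(C)C(C)(C)C)[C@@H]2O[Si](C)(C)c1ccccc1 | intermediate
22 | (3R,4S)-3-[(5R)-1,5-dihydroxy-3-methyl-8-oxo-5,6,7,8-tetrahydronaphthalen-2-yl]-4,5-dihydroxy-7-methyl-3,4-dihydronaphthalen-1(2H)-one | Cc1cc(O)c2c(c1)C(=O)C[C@H](c1c(C)cc3c(c1O)C(=O)CC[C@H]3O)[C@@H]2O | target

**Step count and risks**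

Total step count: 13. Longest linear sequence: 10 steps (steps 1–8, 12 and 13).

The three steps most likely to fail:

First, step 12 (the labelled step). The anion relay may stop at ketone 19 without the Brook shift, or the ring closure may occur with poor facial selectivity under diamine control. The fallback forms the two bonds one after the other by known reactions and sets out from 11 and 16. Wittig reaction of 11 with Ph3P=CHCHO (toluene, 80 °C) should give the enal (2E)-3-ArB-prop-2-enal F1. A carbene-catalysed homoenolate annulation of F1 with 16 (chiral aminoindanol-derived triazolium salt, DBU, THF) should form the C3–C4 bond and give the 4,5-cis lactone 5-{2-bromo-4-methyl-6-[(triisopropylsilyl)oxy]phenyl}-4-ArB-dihydrofuran-2(3H)-one F2, the catalyst fixing the carbon that bears ArB. Reversible ionisation of the benzylic lactone C–O bond (TMSOTf cat., CH2Cl2, −40 °C) should equilibrate it to the 4,5-trans lactone F3, both centres then being as in 21. Bromine–lithium exchange with t-BuLi (THF, −100 °C) and intramolecular acyl transfer to the aryllithium (Parham-type, bond C1–C8a) should give (3R,4S)-3-ArB-4-hydroxy-7-methyl-5-[(triisopropylsilyl)oxy]-3,4-dihydronaphthalen-1(2H)-one F4. F4 is desilylated under the conditions of step 13 and so comes back to the route at 22.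

Second, step 4. The diketone may tautomerise back to triol 6 and be re-oxidised by air, and hydride transfer may be poorly regio- or enantioselective. The fallback replaces asymmetric catalysis by resolution and sets out from 7. NaBH4 (MeOH, −20 °C) should reduce the non-chelated ketone to racemic 4,8-dihydroxy-6-methyl-3,4-dihydronaphthalen-1(2H)-one F5. Lipase-catalysed acylation (immobilised Candida antarctica lipase B, vinyl acetate, t-BuOMe) should convert the R enantiomer into (4R)-4-acetoxy-8-hydroxy-6-methyl-3,4-dihydronaphthalen-1(2H)-one F6. F6 is separated from the unreacted S alcohol and methanolysed (K2CO3, MeOH) to 8, where the route is rejoined.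

Third, step 6. Electrophilic substitution at the hindered ortho position of the chelated, deactivated phenol may be sluggish and the hydride shift to formaldehyde incomplete. The fallback introduces the carbon by a sigmatropic shift and sets out from 9. O-Allylation (allyl bromide, K2CO3, DMF) should give (4R)-8-(allyloxy)-4-[(tert-butyldimethylsilyl)oxy]-6-methyl-3,4-dihydronaphthalen-1(2H)-one F7. Aromatic Claisen rearrangement (N,N-diethylaniline, 190 °C) to the only free ortho position should give (4R)-7-allyl-4-[(tert-butyldimethylsilyl)oxy]-8-hydroxy-6-methyl-3,4-dihydronaphthalen-1(2H)-one F8. Alkene isomerisation (RuHCl(CO)(PPh3)3 cat., toluene, 80 °C) should give (4R)-4-[(tert-butyldimethylsilyl)oxy]-8-hydroxy-6-methyl-7-[(1E)-prop-1-en-1-yl]-3,4-dihydronaphthalen-1(2H)-one F9. Ozonolysis (O3, CH2Cl2, −78 °C; Me2S) should give aldehyde 10, where the route is rejoined.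

**Further compounds**

F1 | step 12 | (2E)-3-ArB-prop-2-enal | O=C/C=C/c1c(C)cc2c3c1O[Si](C(C)(C)C)(C(C)(C)C)OC3=CC[C@H]2O[Si](C)(C)C(C)(C)C
F2 | step 12 | 4,5-cis-5-{2-bromo-4-methyl-6-[(triisopropylsilyl)oxy]phenyl}-4-ArB-dihydrofuran-2(3H)-one (C4 as in 21, C5 epimeric) | O=C1C[C@H](c2c(C)cc3c4c2O[Si](C(C)(C)C)(C(C)(C)C)OC4=CC[C@H]3O[Si](C)(C)C(C)(C)C)[C@H](c2c(Br)cc(C)cc2O[Si](C(C)C)(C(C)C)C(C)C)O1
F3 | step 12 | 4,5-trans-5-{2-bromo-4-methyl-6-[(triisopropylsilyl)oxy]phenyl}-4-ArB-dihydrofuran-2(3H)-one (both centres as in 21) | O=C1C[C@H](c2c(C)cc3c4c2O[Si](C(C)(C)C)(C(C)(C)C)OC4=CC[C@H]3O[Si](C)(C)C(C)(C)C)[C@@H](c2c(Br)cc(C)cc2O[Si](C(C)C)(C(C)C)C(C)C)O1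
F4 | step 12 | (3R,4S)-3-ArB-4-hydroxy-7-methyl-5-[(triisopropylsilyl)oxy]-3,4-dihydronaphthalen-1(2H)-one | Cc1cc(O[Si](C(C)C)(C(C)C)C(C)C)c2c(c1)C(=O)C[C@H](c1c(C)cc3c4c1O[Si](C(C)(C)C)(C(C)(C)C)OC4=CC[C@H]3O[Si](C)(C)C(C)(C)C)[C@@H]2O
F5 | step 4 | rac-4,8-dihydroxy-6-methyl-3,4-dihydronaphthalen-1(2H)-one | O=C1CCC(O)c2cc(C)cc(O)c21
F6 | step 4 | (4R)-4-acetoxy-8-hydroxy-6-methyl-3,4-dihydronaphthalen-1(2H)-one | O=C1CC[C@@H](OC(C)=O)c2cc(C)cc(O)c21
F7 | step 6 | (4R)-8-(allyloxy)-4-[(tert-butyldimethylsilyl)oxy]-6-methyl-3,4-dihydronaphthalen-1(2H)-one | O=C1CC[C@@H](O[Si](C)(C)C(C)(C)C)c2cc(C)cc(OCC=C)c21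
F8 | step 6 | (4R)-7-allyl-4-[(tert-butyldimethylsilyl)oxy]-8-hydroxy-6-methyl-3,4-dihydronaphthalen-1(2H)-one | C=CCc1c(C)cc2c(c1O)C(=O)CC[C@H]2O[Si](C)(C)C(C)(C)C
F9 | step 6 | (4R)-4-[(tert-butyldimethylsilyl)oxy]-8-hydroxy-6-methyl-7-[(1E)-prop-1-en-1-yl]-3,4-dihydronaphthalen-1(2H)-one | C/C=C/c1c(C)cc2c(c1O)C(=O)CC[C@H]2O[Si](C)(C)C(C)(C)C
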